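**Retrosynthetic overview**
1. The three MOM ethers are removed last. The enone C=C is cut by a Claisen–Schmidt disconnection into an 8-acetylchroman and 4-(methoxymethoxy)benzaldehyde.
2. The pyran ring is cut at both of its bonds to the benzene ring at once, C4–C4a and O1–C8a. This gives an aryl iodide (iodine on the future C8a) and a five-carbon bromo alcohol, BrCH2–CH(OMOM)–C(CH3)2–OH, that already carries O1, C2 with its two methyl groups, and the C3 stereocentre. One palladium/norbornene operation joins them.
3. Enabling feature: C8a lies between C8, whose acyl group blocks one ortho position, and C4a, the only ortho C–H. C4 and O1 are 1,3-related through C3 and C2, and O1 sits on a carbon without hydrogen, so one bromo tertiary alcohol can act first as carbon electrophile and then as oxygen nucleophile.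
4. The aryl iodide comes from 5-iodoresorcinol (C-acetylation, MOM on the para hydroxyl, methyl on the chelated hydroxyl). The bromo alcohol comes from methyl (S)-glycidate (bromide opening, MOM, two MeMgBr), which supplies the only stereocentre.
5. Order of rings: benzene ring A is bought, the pyran ring is closed in step 7, and the 4-hydroxyphenyl ring B is attached in step 8.

Key step: step 7

Remark: read from the SMILES, the single stereocentre (C3 of the chroman) is S; chroman numbering (O1, C2, C3, C4, C4a, C5 to C8, C8a) is used throughout, and MOM = methoxymethyl.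

**Step 1**
Reactants: 1 5-iodobenzene-1,3-diol (5-iodoresorcinol)
Product: 2 1-(2,4-dihydroxy-6-iodophenyl)ethan-1-one
Conditions: AcOH, ZnCl2 (1.5 equiv), 140 °C; then 1 M HCl
Reagents that add atoms: acetic acid, CC(=O)O
Why: Nencki-type Friedel–Crafts C-acylation of a resorcinol; both hydroxyl groups direct to C4 (para to one, ortho to the other), the iodine sits on the carbon meta to both and is therefore not prone to ipso-protonation, and the product is deactivated against a second acylation.

**Step 2**
Reactants: 2 1-(2,4-dihydroxy-6-iodophenyl)ethan-1-one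
Product: 3 1-[2-hydroxy-6-iodo-4-(methoxymethoxy)phenyl]ethan-1-one
Conditions: MOMCl (1.05 equiv), K2CO3 (1.5 equiv), acetone, 0 °C to rt
Reagents that add atoms: chloromethyl methyl ether, COCCl
Why: Williamson-type O-alkylation; the 2-OH is held in a hydrogen bond to the acetyl oxygen and is the less acidic and less nucleophilic phenol, so one equivalent of MOMCl should take the para 4-OH.

**Step 3**
Reactants: 3 1-[2-hydroxy-6-iodo-4-(methoxymethoxy)phenyl]ethan-1-one
Product: 4 1-[2-iodo-6-methoxy-4-(methoxymethoxy)phenyl]ethan-1-one
Conditions: MeI (2 equiv), K2CO3 (2 equiv), DMF, 40 °C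
Reagents that add atoms: iodomethane, CI
Why: Williamson ether synthesis on the remaining chelated phenol, the only acidic O–H left; the MOM ether, the aryl iodide and the methyl ketone are inert to K2CO3/MeI.

**Step 4**
Reactants: 5 methyl (2S)-oxirane-2-carboxylate (methyl (S)-glycidate)
Product: 6 methyl (2R)-3-bromo-2-hydroxypropanoate
Conditions: LiBr (1.5 equiv), AcOH (2 equiv), THF, rt
Reagents that add atoms: lithium bromide, [Li+].[Br-]
Why: Acid-assisted SN2 opening of the epoxide by bromide at the unsubstituted C3, the usual regiochemistry for glycidic esters; the stereocentre C2 is not attacked and keeps its configuration (the descriptor changes from S to R only because CH2Br outranks the ester carbon).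

**Step 5**
Reactants: 6 methyl (2R)-3-bromo-2-hydroxypropanoate
Product: 7 methyl (2R)-3-bromo-2-(methoxymethoxy)propanoate
Conditions: MOMCl (1.5 equiv), iPr2NEt (2 equiv), CH2Cl2, 0 °C to rt
Reagents that add atoms: chloromethyl methyl ether, COCCl
Why: Standard alkoxymethylation of a secondary alcohol with MOMCl and a hindered amine base, mild enough that the bromohydrin should not close back to the epoxide; an acetal is chosen because, unlike a silyl group, it cannot migrate to a neighbouring alkoxide in steps 6 and 7.

**Step 6**
Reactants: 7 methyl (2R)-3-bromo-2-(methoxymethoxy)propanoate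
Product: 9 (3R)-4-bromo-3-(methoxymethoxy)-2-methylbutan-2-ol, via methyl ketone 8 (not isolated)
Conditions: MeMgBr (2.3 equiv), THF, −78 to −20 °C; then cold H2O
Reagents that add atoms: methylmagnesium bromide, C[Mg]Br
Why: Double Grignard addition to the ester through methyl ketone 8; the α-alkoxy group makes the carbonyl group more electrophilic by chelation to magnesium, so addition at low temperature should outrun enolisation, and the stereocentre is not involved.

**Step 7**
Reactants: 4 1-[2-iodo-6-methoxy-4-(methoxymethoxy)phenyl]ethan-1-one; 9 (3R)-4-bromo-3-(methoxymethoxy)-2-methylbutan-2-ol (1.5 equiv)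
Product: 11 1-[(3S)-7-methoxy-3,5-bis(methoxymethoxy)-2,2-dimethyl-3,4-dihydro-2H-chromen-8-yl]ethan-1-one, via arylpalladium bromide 10 (not isolated)
Conditions: Pd(OAc)2 (10 mol %), XPhos (20 mol %), norbornene (1.5 equiv), Cs2CO3 (3 equiv), 1,4-dioxane, 100 °C, Ar
Reagents that add atoms: none
Why: Proposed new method: a Catellani-type (palladium/norbornene) ortho-alkylation/ipso-etherification, in which zerovalent palladium inserts into the C–I bond of 4, norbornene carbopalladation and C–H palladation at the only free ortho carbon give an aryl–norbornyl palladacycle of divalent palladium, the primary C–Br bond of 9 adds oxidatively to give tetravalent palladium, and aryl–alkyl reductive elimination followed by norbornene extrusion delivers arylpalladium bromide 10, whose tethered tertiary alkoxide then closes the ring by C(aryl)–O reductive elimination. The closest known reaction types are the palladium/norbornene annulation of aryl iodides with epoxides to 2,3-dihydrobenzofurans (same bond pair, five-membered ring, secondary alkoxide) and the palladium-catalysed intramolecular aryl etherification of tertiary alcohols to 2,2-dialkylchromans; new here is their combination with a 3-bromo tertiary alcohol so that the six-membered ring is formed. The pyran ring closes by a formal 6-exo attack of the alkoxide oxygen on the ipso carbon C8a through a seven-membered aryl(alkoxo)palladium chelate, favoured by the gem-dimethyl group and by the absence of a β-hydrogen on the carbinol carbon. No stereocentre is created: C3 comes from 9 and is not touched, since bond formation occurs only at the CH2 carbon and at oxygen and alkyl–palladium species with β-hydrogens exist only as short-lived tetravalent intermediates (the descriptor changes from R to S only because CH2Br outranks the carbinol carbon and CH2–aryl does not). The step needs site selectivity, secured by the acetyl group at C8, which blocks the second ortho position and, together with the new alkyl group, forces norbornene extrusion; it also needs six- over five-membered ring closure, secured by masking the secondary oxygen as a non-migrating MOM ether so that only the tertiary hydroxyl can bind palladium.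

**Step 8**
Reactants: 11 1-[(3S)-7-methoxy-3,5-bis(methoxymethoxy)-2,2-dimethyl-3,4-dihydro-2H-chromen-8-yl]ethan-1-one; 12 4-(methoxymethoxy)benzaldehyde (1.2 equiv)
Product: 14 (2E)-1-[(3S)-7-methoxy-3,5-bis(methoxymethoxy)-2,2-dimethyl-3,4-dihydro-2H-chromen-8-yl]-3-[4-(methoxymethoxy)phenyl]prop-2-en-1-one, via aldol adduct 13 (not isolated)
Conditions: KOH, EtOH/H2O, rt to 40 °C
Reagents that add atoms: none
Why: Claisen–Schmidt condensation: the methyl ketone is the only enolisable partner and the aldehyde has no α-hydrogen, aldol 13 loses water by E1cB to the conjugated, thermodynamically favoured E-enone, and the acetal groups and the non-acidic C3 stereocentre are stable to hydroxide.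

**Step 9**
Reactants: 14 (2E)-1-[(3S)-7-methoxy-3,5-bis(methoxymethoxy)-2,2-dimethyl-3,4-dihydro-2H-chromen-8-yl]-3-[4-(methoxymethoxy)phenyl]prop-2-en-1-one
Product: 15 (2E)-1-[(3S)-3,5-dihydroxy-7-methoxy-2,2-dimethyl-3,4-dihydro-2H-chromen-8-yl]-3-(4-hydroxyphenyl)prop-2-en-1-one
Conditions: HCl (3 M in MeOH), 45 °C
Reagents that add atoms: none
Why: Acid-catalysed transacetalisation to methanol removes the two aryl MOM ethers and the one alkyl MOM ether; no phenol ortho to the carbonyl group is set free (those positions carry the ring oxygen O1 and the methyl ether), so no flavanone can form, and the secondary carbinol does not ionise under these conditions, so C3 stays S.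

**Compound list**
1 | 5-iodobenzene-1,3-diol | Oc1cc(O)cc(I)c1 | starting material
2 | 1-(2,4-dihydroxy-6-iodophenyl)ethan-1-one | CC(=O)c1c(O)cc(O)cc1I | intermediate
3 | 1-[2-hydroxy-6-iodo-4-(methoxymethoxy)phenyl]ethan-1-one | CC(=O)c1c(O)cc(OCOC)cc1I | intermediate
4 | 1-[2-iodo-6-methoxy-4-(methoxymethoxy)phenyl]ethan-1-one | CC(=O)c1c(OC)cc(OCOC)cc1I | intermediate
5 | methyl (2S)-oxirane-2-carboxylate | COC(=O)[C@@H]1CO1 | starting material
6 | methyl (2R)-3-bromo-2-hydroxypropanoate | COC(=O)[C@@H](O)CBr | intermediate
7 | methyl (2R)-3-bromo-2-(methoxymethoxy)propanoate | COC(=O)[C@@H](OCOC)CBr | intermediate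
8 | (3R)-4-bromo-3-(methoxymethoxy)butan-2-one (formed in the flask, not isolated) | CC(=O)[C@@H](OCOC)CBr | intermediate
9 | (3R)-4-bromo-3-(methoxymethoxy)-2-methylbutan-2-ol | CC(C)(O)[C@@H](OCOC)CBr | intermediate
10 | {2-acetyl-6-[(2S)-3-hydroxy-2-(methoxymethoxy)-3-methylbutyl]-3-methoxy-5-(methoxymethoxy)phenyl}palladium bromide (phosphine ligand omitted; formed in the flask, not isolated) | CC(=O)c1c(OC)cc(OCOC)c(C[C@H](OCOC)C(C)(C)O)c1[Pd]Br | intermediate
11 | 1-[(3S)-7-methoxy-3,5-bis(methoxymethoxy)-2,2-dimethyl-3,4-dihydro-2H-chromen-8-yl]ethan-1-one | CC(=O)c1c(OC)cc(OCOC)c2c1OC(C)(C)[C@@H](OCOC)C2 | intermediate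
12 | 4-(methoxymethoxy)benzaldehyde | COCOc1ccc(C=O)cc1 | starting material
13 | 3-hydroxy-1-[(3S)-7-methoxy-3,5-bis(methoxymethoxy)-2,2-dimethyl-3,4-dihydro-2H-chromen-8-yl]-3-[4-(methoxymethoxy)phenyl]propan-1-one (both carbinol epimers; formed in the flask, not isolated) | COCOc1ccc(C(O)CC(=O)c2c(OC)cc(OCOC)c3c2OC(C)(C)[C@@H](OCOC)C3)cc1 | intermediate
14 | (2E)-1-[(3S)-7-methoxy-3,5-bis(methoxymethoxy)-2,2-dimethyl-3,4-dihydro-2H-chromen-8-yl]-3-[4-(methoxymethoxy)phenyl]prop-2-en-1-one | COCOc1ccc(/C=C/C(=O)c2c(OC)cc(OCOC)c3c2OC(C)(C)[C@@H](OCOC)C3)cc1 | intermediate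
15 | (2E)-1-[(3S)-3,5-dihydroxy-7-methoxy-2,2-dimethyl-3,4-dihydro-2H-chromen-8-yl]-3-(4-hydroxyphenyl)prop-2-en-1-one | COc1cc(O)c2c(c1C(=O)/C=C/c1ccc(O)cc1)OC(C)(C)[C@@H](O)C2 | target

**Step count**
Total: 9 steps. Longest linear sequence: 6 steps (steps 1, 2, 3, 7, 8, 9; the branch through steps 4, 5, 6 is equally long).

**Steps most likely to fail, with fallbacks**

Step 7 (Proposed new method). Oxidative addition of the β-branched, β-oxygenated primary bromide to the aryl–norbornyl palladacycle may be too slow at a C–H site flanked by the MOM ether. Alternatively, C–O reductive elimination from the hindered tertiary alkoxide may lag, so that norbornene-incorporating side paths or proto-depalladation take over. The fallback uses known chemistry only, sets out from 4 and returns at 11.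
- The C–I bond is hydroxylated (Pd2(dba)3, 2-di-tert-butylphosphino-2',4',6'-triisopropylbiphenyl, KOH, 1,4-dioxane/H2O, 100 °C) to the phenol 1-[2-hydroxy-6-methoxy-4-(methoxymethoxy)phenyl]ethan-1-one F1.
- Condensation with 3-methylbut-2-enal (ethylenediammonium diacetate, toluene, 110 °C; Knoevenagel condensation followed by oxa-6π electrocyclisation at the carbon ortho to the free hydroxyl) should give the chromene 1-[7-methoxy-5-(methoxymethoxy)-2,2-dimethyl-2H-chromen-8-yl]ethan-1-one F2.
- Jacobsen–Katsuki epoxidation with (S,S)-N,N'-bis(3,5-di-tert-butylsalicylidene)-1,2-cyclohexanediaminomanganese chloride (5 mol %), m-CPBA and N-methylmorpholine N-oxide in CH2Cl2 at −78 °C should give the epoxide 1-[(3S,4S)-3,4-epoxy-7-methoxy-5-(methoxymethoxy)-2,2-dimethyl-3,4-dihydro-2H-chromen-8-yl]ethan-1-one F3. The face is set by the catalyst; the enantiomeric catalyst would be used if the sense proved opposite.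
- Hydrogenolysis of the benzylic C4–O bond (H2, Pd/C, EtOAc, rt) should give the alcohol 1-[(3S)-3-hydroxy-7-methoxy-5-(methoxymethoxy)-2,2-dimethyl-3,4-dihydro-2H-chromen-8-yl]ethan-1-one F4.
- MOMCl/iPr2NEt in CH2Cl2 then gives 11.

Step 6. The Grignard reagent may deprotonate α to the ester with loss of bromide (β-elimination, which would also erase the stereocentre), or the new tertiary alkoxide may displace bromide on warming. The fallback sets out from 5 and returns at 9; it adds the two methyl groups before any bromide is present.
- Ester 5 is treated with MeMgBr (2.2 equiv, THF, −78 °C) to give the epoxy alcohol 2-[(2S)-oxiran-2-yl]propan-2-ol F5.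
- LiBr/AcOH in THF opens the epoxide at the terminal carbon to the diol (3R)-4-bromo-2-methylbutane-2,3-diol F6.
- MOMCl/iPr2NEt (CH2Cl2, 0 °C) should protect the secondary hydroxyl selectively over the hindered tertiary one, which returns to 9.

Step 1. Regiocontrol may be lost (acylation between the two hydroxyl groups instead of next to the large iodine), or iodine may be lost under acid at 140 °C. The fallback sets out from 1 and returns at 2.
- Both phenols are methylated (MeI, K2CO3, acetone, reflux) to the diether 1-iodo-3,5-dimethoxybenzene F7.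
- Friedel–Crafts acetylation under mild conditions (AcCl, SnCl4, CH2Cl2, 0 °C), for which the position flanked by two methoxy groups is sterically closed, should give the ketone 1-(2-iodo-4,6-dimethoxyphenyl)ethan-1-one F8.
- BBr3 (CH2Cl2, −78 °C to rt) cleaves both methyl ethers and returns to 2.

**Further compounds**
F1 | step 7 | 1-[2-hydroxy-6-methoxy-4-(methoxymethoxy)phenyl]ethan-1-one | CC(=O)c1c(O)cc(OCOC)cc1OC
F2 | step 7 | 1-[7-methoxy-5-(methoxymethoxy)-2,2-dimethyl-2H-chromen-8-yl]ethan-1-one | CC(=O)c1c(OC)cc(OCOC)c2c1OC(C)(C)C=C2
F3 | step 7 | 1-[(3S,4S)-3,4-epoxy-7-methoxy-5-(methoxymethoxy)-2,2-dimethyl-3,4-dihydro-2H-chromen-8-yl]ethan-1-one | CC(=O)c1c(OC)cc(OCOC)c2c1OC(C)(C)[C@H]3O[C@@H]23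
F4 | step 7 | 1-[(3S)-3-hydroxy-7-methoxy-5-(methoxymethoxy)-2,2-dimethyl-3,4-dihydro-2H-chromen-8-yl]ethan-1-one | CC(=O)c1c(OC)cc(OCOC)c2c1OC(C)(C)[C@@H](O)C2
F5 | step 6 | 2-[(2S)-oxiran-2-yl]propan-2-ol | CC(C)(O)[C@@H]1CO1
F6 | step 6 | (3R)-4-bromo-2-methylbutane-2,3-diol | CC(C)(O)[C@@H](O)CBr
F7 | step 1 | 1-iodo-3,5-dimethoxybenzene | COc1cc(OC)cc(I)c1
F8 | step 1 | 1-(2-iodo-4,6-dimethoxyphenyl)ethan-1-one | CC(=O)c1c(OC)cc(OC)cc1I
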